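(The earlier runs and the new flask are simulated with made-up constants, noise included.)

Read the rates first.

the same everywhere: left-handed substrate 0.20 M; right-handed substrate 0.20 M; added ligand 15 mM

| charge | reagent | free catalyst | remark | time |
|---|---|---|---|---|
| eta | 0.16 M | 6.6 mM | run made earlier |  |
| gamma | 0.16 M | 22 mM | run made earlier |  |
| autumn | 0.160 M | 11 mM |  | 20 min |
| dusk | 0.160 M | 30 mM |  | 20 min |

| run | time / min | right-handed substrate / % | left-handed substrate / % | left-handed product / % |
|---|---|---|---|---|
| eta | 2.00 | 50.7 | 49.3 | 0.8 |
| eta | 4.00 | 51.0 | 48.3 | 1.3 |
| eta | 6.00 | 50.0 | 47.3 | 3.5 |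
| eta | 8.00 | 49.0 | 44.9 | 2.4 |
| eta | 10.0 | 49.8 | 47.0 | 2.3 |
| gamma | 2.00 | 50.2 | 47.5 | 3.5 |
| gamma | 4.00 | 50.3 | 43.6 | 4.0 |
| gamma | 6.00 | 50.6 | 41.7 | 6.8 |
| gamma | 8.00 | 50.1 | 41.9 | 8.2 |
| gamma | 10.0 | 49.6 | 39.7 | 9.7 |

(scatter of a reading: 1 percentage point)

- the flask that ends with the higher excess of right-handed substrate over left-handed substrate among what is left of the two, or "neither" when 2 percentage points or less lies between them (autumn / dusk / neither)
- excess of right-handed substrate over left-handed substrate among what is left of the two at the end, autumn
- excess of right-handed substrate over left-handed substrate among what is left of the two at the end, dusk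

- free catalyst is single-handed; left-handed substrate and right-handed substrate are mirror images of each other, charged as a racemate, each of them at the stated concentration
- an excess is the difference of the two amounts in percent of their sum
- an excess is below zero if the other one leads

In both runs the right-handed substrate stays flat within the scatter, so the reckoning here, which is my own, follows the left-handed substrate as a fraction l of its charge and the reagent as a fraction b of its own. The reagent is the limiting reagent, its charge smaller than that of the left-handed substrate by the ratio β = 1.25, so if it is used one for one, b falls β times as fast as l. Taking the rate as proportional to catalyst charged, to l and to b, one quantity carries the reckoning: the start time τ, the charge of left-handed substrate divided by its opening rate, which on that assumption scales inversely with the catalyst charge. Elapsed time over τ then equals ln(l/b) divided by (β minus one).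

The gamma run has lost 20.0% of its left-handed charge at 10.0 min, the mean of the substrate and product readings, which gives 38.7 min. The eta run, having lost 5.30%, gives a looser 53.2 min at gamma's catalyst, so gamma's value is kept. Autumn then has τ = 77.5 min and dusk 28.4 min. Autumn's catalyst times time equals gamma's, so autumn is reckoned to lose 20.0% and to end at 0.600 of its opening rate. Dusk is reckoned to lose 39.2% and to end at about a third of its opening rate. The excesses come to 11.1% for autumn and 24.4% for dusk.

The forecast names dusk, with 11.5% for autumn and 27% for dusk, above my dusk figure, holding that “so the rate is roughly first order in catalyst”.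

The simulation gives dusk: 9.15% for autumn and 20.7% for dusk.

    reagent + free catalyst + left-handed substrate → free catalyst + left-handed product (k = 0.339 M⁻² s⁻¹)
    free catalyst ⇌ dormant form (K = 2.30, k = 0.00955 s⁻¹)
    reagent + free catalyst + right-handed substrate → free catalyst + right-handed product (k = 0.0113 M⁻² s⁻¹)
    free catalyst + added ligand ⇌ idle complex (K = 54.6 M⁻¹, k = 0.0498 M⁻¹ s⁻¹)
    reagent + free catalyst → spent catalyst (k = 6.18 × 10⁻⁴ M⁻¹ s⁻¹)

Autumn keeps 83% of its left-handed charge; with b taken one for one from that loss, its start time reads 93.1 min, longer than the reckoned 77.5 min. The neighbour of autumn, charged with 19.0 mM of free catalyst, then has τ = 53.9 min, which leaves 73.8% of its left-handed charge. That neighbour ends with 74% of its left-handed charge and an excess of 14.6%.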